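**Plan**

- **Cuts.** The first cut is the acrylate Cα=Cβ bond (retro Knoevenagel–Doebner). It parts a 7-formyl benzodioxane acid from the malonic half ester of (R)-3-(4-hydroxy-3-methoxyphenyl)lactic acid. Next come the C2–H and C3–H bonds of dioxane ring B (retro hydrogenation to the flat 1,4-benzodioxine), then C3–O4 and last C2–O1. This leads back to a 4-O-protected 3,4-dihydroxybenzaldehyde and an aroyl diazoacetate.
- **Forward order.** The three benzene rings are bought. C2–O1 is made first, by carbenoid O–H insertion at the oxygen meta to the formyl group. Ring B then closes at C3–O4 (oxygen para to formyl) with loss of water, its C2=C3 bond is hydrogenated, and the lactate chain is joined last through the new C=C bond.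
- **Enabling feature.** In ring B the C2 carboxylic acid and the C3 catechol ring are cis, so H-2 and H-3 share one face, and C2 carries a native CO2H that can bind a metal. Syn addition of H2 to C2=C3 of the 3-aryl-1,4-benzodioxine-2-carboxylic acid maps exactly onto this diad.
- **Stereochemistry.** C2 and C3 (2S,3S) come from that single ligand-controlled hydrogenation, the lactate centre (R) from enzymatic reduction of the arylpyruvic acid, and the E-alkene from the decarboxylative condensation.

Key step: step 8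

Assumption: the sense of induction of the spiro ligand on this substrate class cannot be derived from a close analogue. The (Sa,S) ligand is written, and its mirror image would be taken if the first run should deliver the (2R,3R) acid.

**Step 1**
Reactants: 1 3,4-dihydroxybenzaldehyde
Product: 2 3-hydroxy-4-(4-methoxybenzyloxy)benzaldehyde
Conditions: 4-methoxybenzyl chloride, NaHCO3, NaI (cat), DMF, 40 °C
Reagents that add atoms: 4-methoxybenzyl chloride, COc1ccc(CCl)cc1
Why: Williamson ether synthesis under a base too weak to ionise both phenols: the 4-OH, acidified by the para formyl group, is deprotonated and alkylated preferentially (iodide catalysis through the benzylic iodide), which leaves the 3-OH free for step 5.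

**Step 2**
Reactants: 3 3,4-dihydroxybenzoic acid
Product: 5 3,4-bis(tert-butyldimethylsilyloxy)benzoic acid, via tris-silyl ester 4 (not isolated)
Conditions: TBSCl, imidazole, DMF, rt; then AcOH/THF/H2O, rt
Reagents that add atoms: tert-butyldimethylsilyl chloride, CC(C)(C)[Si](C)(C)Cl
Why: Exhaustive silylation followed by selective hydrolysis of the much more labile silyl ester in aqueous acetic acid is the routine way to O-silylated hydroxybenzoic acids, the aryl silyl ethers being stable to weak acid.

**Step 3**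
Reactants: 5 3,4-bis(tert-butyldimethylsilyloxy)benzoic acid; 6 Meldrum's acid (2,2-dimethyl-1,3-dioxane-4,6-dione)
Product: 8 tert-butyl 3-[3,4-bis(tert-butyldimethylsilyloxy)phenyl]-3-oxopropanoate, via acyl Meldrum's acid 7 (not isolated)
Conditions: DCC, DMAP, CH2Cl2, 0 °C to rt; filtration, aq KHSO4 wash, concentration; then t-BuOH, toluene, 90 °C
Reagents that add atoms: tert-butanol, CC(C)(C)O
Why: C-acylation of Meldrum's acid by the carbodiimide-activated acid (DMAP catalysis) and thermal tert-butanolysis of the acyl Meldrum's acid with loss of acetone and CO2 is the standard Meldrum's acid synthesis of β-keto esters and leaves the aryl silyl ethers alone.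

**Step 4**
Reactants: 8 tert-butyl 3-[3,4-bis(tert-butyldimethylsilyloxy)phenyl]-3-oxopropanoate
Product: 9 tert-butyl 3-[3,4-bis(tert-butyldimethylsilyloxy)phenyl]-2-diazo-3-oxopropanoate
Conditions: 4-acetamidobenzenesulfonyl azide, Et3N, MeCN, 0 °C to rt
Reagents that add atoms: 4-acetamidobenzenesulfonyl azide, CC(=O)Nc1ccc(S(=O)(=O)N=[N+]=[N-])cc1
Why: Regitz diazo transfer: the enolate of the 1,3-dicarbonyl unit attacks the terminal nitrogen of the sulfonyl azide and the adduct collapses to the 2-diazo-1,3-dicarbonyl compound and the sulfonamide.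

**Step 5**
Reactants: 2 3-hydroxy-4-(4-methoxybenzyloxy)benzaldehyde; 9 tert-butyl 3-[3,4-bis(tert-butyldimethylsilyloxy)phenyl]-2-diazo-3-oxopropanoate
Product: 10 racemic tert-butyl 3-[3,4-bis(tert-butyldimethylsilyloxy)phenyl]-2-[5-formyl-2-(4-methoxybenzyloxy)phenoxy]-3-oxopropanoate
Conditions: Rh2(OAc)4 (1 mol%), ClCH2CH2Cl, 80 °C, slow addition of 9
Reagents that add atoms: none
Why: Rhodium-carbenoid O–H insertion, well known for phenols and 2-diazo-3-oxo esters: the electrophilic carbenoid is captured by the free 3-OH faster than by the formyl oxygen or the arenes, a proton shift in the oxonium ylide completes the C2–O1 bond, and the new stereocentre is racemic and of no consequence because step 6 makes C2 trigonal.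

**Step 6**
Reactants: 10 racemic tert-butyl 3-[3,4-bis(tert-butyldimethylsilyloxy)phenyl]-2-[5-formyl-2-(4-methoxybenzyloxy)phenoxy]-3-oxopropanoate
Product: 13 tert-butyl 3-[3,4-bis(tert-butyldimethylsilyloxy)phenyl]-7-formyl-1,4-benzodioxine-2-carboxylate, via free phenol keto ester 11 (not isolated), via cyclic hemiketal 12 (not isolated)
Conditions: TFA (5 vol%), anisole, 4 Å MS, CH2Cl2, 0 °C to rt
Reagents that add atoms: none
Why: Acidolysis of the 4-methoxybenzyl aryl ether (SN1, cation trapped by anisole in a Friedel–Crafts alkylation) frees the 4-OH, which adds to the aryl ketone in a 6-exo-trig hemiketalisation, and acid-catalysed loss of water through the aryl-stabilised oxocarbenium ion with removal of the acidic C2–H gives the conjugated enol ether, the cold dilute acid being chosen so that the tert-butyl ester outlasts ring closure.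

**Step 7**
Reactants: 13 tert-butyl 3-[3,4-bis(tert-butyldimethylsilyloxy)phenyl]-7-formyl-1,4-benzodioxine-2-carboxylate
Product: 14 3-[3,4-bis(tert-butyldimethylsilyloxy)phenyl]-7-formyl-1,4-benzodioxine-2-carboxylic acid
Conditions: TFA/CH2Cl2 (1:3), anhydrous, 0 °C to rt
Reagents that add atoms: none
Why: Acidolysis of the tert-butyl ester (E1 loss of 2-methylpropene) is compatible with aryl silyl ethers and the aryl aldehyde, and once C2=C3 is in place the liberated acid is an acrylic acid and no longer a β-keto acid, so that it should not lose CO2 as long as water is kept out.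

**Step 8**
Reactants: 14 3-[3,4-bis(tert-butyldimethylsilyloxy)phenyl]-7-formyl-1,4-benzodioxine-2-carboxylic acid
Product: 15 (2S,3S)-3-[3,4-bis(tert-butyldimethylsilyloxy)phenyl]-7-formyl-2,3-dihydro-1,4-benzodioxine-2-carboxylic acid (CO2H and aryl cis)
Conditions: [Ir(cod)(L*)][B(3,5-(CF3)2C6H3)4] (2 mol%), L* = (Sa,S)-7-[bis(3,5-di-tert-butylphenyl)phosphanyl]-7'-(4-benzyl-4,5-dihydrooxazol-2-yl)-1,1'-spirobiindane, Et3N (0.5 equiv), H2 (30 bar), MeOH, 45 °C; then aq citric acid
Reagents that add atoms: none
Why: Proposed new method: the triethylammonium carboxylate of 14 binds the cationic dihydride of trivalent iridium and so pins the C2=C3 bond in the pocket of the spiro P,N ligand; one hydride migrates to C2 to leave a five-membered iridacycle (Ir–O–C(=O)–C2–C3), and after uptake of a second H2 the C3–H bond forms by reductive elimination on the same face. The closest known reaction types are the carboxyl-directed iridium/spiro phosphine-oxazoline hydrogenations of α-aryloxy and α-alkoxy acrylic acids and of tetrasubstituted acrylic acids, and the iridium- or rhodium-catalysed asymmetric hydrogenation of 2-substituted 1,4-benzodioxines, whereas a C=C bond that is tetrasubstituted and carries oxygen on both carbons has not been shown. No ring closes in this step, ring B being in place since step 6. C2 and C3 arise together: their cis relation follows from suprafacial delivery of both hydrogens, and their absolute (2S,3S) sense from the alkene face that the ligand leaves open to the chelated substrate. The step needs face selectivity, preference for the ring alkene over the C7 aldehyde and retention of both ring C–O bonds; the chelating C2 carboxylate secures the first two because only the alkene next to the anchor reaches the metal hydride, and the known α-aryloxy substrates pass through the same β-metallated intermediate without expelling aryloxide. The product leaves the metal as a carboxylate, so C2–H is not removed and the kinetic cis diad should persist.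

**Step 9**
Reactants: 16 vanillin; 17 N-acetylglycine
Product: 20 (Z)-4-(4-acetoxy-3-methoxybenzylidene)-2-methyloxazol-5(4H)-one, via vanillin acetate 18 (not isolated), via 2-methyloxazol-5(4H)-one 19 (not isolated)
Conditions: Ac2O, NaOAc, 110 °C
Reagents that add atoms: acetic anhydride, CC(=O)OC(C)=O
Why: Erlenmeyer–Plöchl azlactone synthesis: acetic anhydride cyclises 17 to oxazolone 19, whose active methylene group condenses with the aldehyde of the in situ acetylated vanillin 18 under acetate catalysis to give the thermodynamically preferred Z-azlactone.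

**Step 10**
Reactants: 20 (Z)-4-(4-acetoxy-3-methoxybenzylidene)-2-methyloxazol-5(4H)-one
Product: 22 3-(4-hydroxy-3-methoxyphenyl)-2-oxopropanoic acid, via acetamidoacrylic acid 21 (not isolated)
Conditions: 3 M aq HCl, reflux
Reagents that add atoms: water, O
Why: Acid hydrolysis of an Erlenmeyer azlactone: ring opening and acetate cleavage give enamide 21, whose hydrolysis releases the largely enolised α-keto acid, the standard access to arylpyruvic acids.

**Step 11**
Reactants: 22 3-(4-hydroxy-3-methoxyphenyl)-2-oxopropanoic acid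
Product: 23 (R)-2-hydroxy-3-(4-hydroxy-3-methoxyphenyl)propanoic acid
Conditions: D-lactate dehydrogenase, formate dehydrogenase, NAD+ (cat), HCO2Na, KH2PO4/K2HPO4 buffer pH 7, 30 °C; then HCl to pH 2
Reagents that add atoms: none
Why: Enzymatic ketone reduction with cofactor recycling: D-lactate dehydrogenase, which accepts arylpyruvates, transfers the hydride of NADH to the Si face of the 2-oxo group and so sets the (R) stereocentre under enzyme control, while formate dehydrogenase regenerates NADH irreversibly.

**Step 12**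
Reactants: 23 (R)-2-hydroxy-3-(4-hydroxy-3-methoxyphenyl)propanoic acid
Product: 24 benzyl (R)-3-(4-benzyloxy-3-methoxyphenyl)-2-hydroxypropanoate
Conditions: BnBr, K2CO3, DMF, rt
Reagents that add atoms: benzyl bromide, BrCc1ccccc1
Why: Double O-alkylation (carboxylate esterification and Williamson etherification) with K2CO3, which ionises only the acid and the phenol, so that the secondary alcohol remains free and the stereocentre is not touched.

**Step 13**
Reactants: 24 benzyl (R)-3-(4-benzyloxy-3-methoxyphenyl)-2-hydroxypropanoate; 6 Meldrum's acid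
Product: 25 3-{[(R)-1-benzyloxy-3-(4-benzyloxy-3-methoxyphenyl)-1-oxopropan-2-yl]oxy}-3-oxopropanoic acid
Conditions: toluene, 110 °C
Reagents that add atoms: none
Why: Thermal alcoholysis of Meldrum's acid: the secondary alcohol opens the dioxanedione with loss of acetone and gives the malonic half ester directly, with the C–O bond of the stereocentre untouched.

**Step 14**
Reactants: 25 3-{[(R)-1-benzyloxy-3-(4-benzyloxy-3-methoxyphenyl)-1-oxopropan-2-yl]oxy}-3-oxopropanoic acid
Product: 26 (R)-2-(carboxyacetoxy)-3-(4-hydroxy-3-methoxyphenyl)propanoic acid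
Conditions: H2 (1 bar), 10% Pd/C, THF, rt
Reagents that add atoms: none
Why: Catalytic hydrogenolysis removes the benzyl ester and the benzyl aryl ether together under neutral conditions that leave the malonate ester and the stereocentre alone, and it is placed before the acrylate alkene exists.

**Step 15**
Reactants: 15 (2S,3S)-3-[3,4-bis(tert-butyldimethylsilyloxy)phenyl]-7-formyl-2,3-dihydro-1,4-benzodioxine-2-carboxylic acid; 26 (R)-2-(carboxyacetoxy)-3-(4-hydroxy-3-methoxyphenyl)propanoic acid
Product: 28 (2S,3S)-3-[3,4-bis(tert-butyldimethylsilyloxy)phenyl]-7-{(E)-3-[(1R)-1-carboxy-2-(4-hydroxy-3-methoxyphenyl)ethoxy]-3-oxoprop-1-enyl}-2,3-dihydro-1,4-benzodioxine-2-carboxylic acid, via arylidenemalonic half ester 27 (not isolated)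
Conditions: pyridine, piperidine (cat), 45 °C, argon
Reagents that add atoms: none
Why: Knoevenagel–Doebner condensation of a malonic half ester: the piperidine-derived iminium ion of the aldehyde is attacked by the malonate enolate, and amine loss and decarboxylation of 27 give the conjugated E-acrylate under thermodynamic control, while both α-oxygenated acids are present as carboxylates and their α-hydrogens (C2–H of ring B and the lactate C–H) therefore resist epimerisation.

**Step 16**
Reactants: 28 bis-silyl ether of the target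
Product: 29 (2S,3S)-7-{(E)-3-[(1R)-1-carboxy-2-(4-hydroxy-3-methoxyphenyl)ethoxy]-3-oxoprop-1-enyl}-3-(3,4-dihydroxyphenyl)-2,3-dihydro-1,4-benzodioxine-2-carboxylic acid (CNP0249420.1)
Conditions: Et3N·3HF, THF, 0 °C to rt; reversed-phase chromatography
Reagents that add atoms: none
Why: Fluoride-induced cleavage of the aryl silyl ethers with a mildly acidic HF–amine complex keeps the liberated 4-hydroxyl group protonated, so that neither the acrylate ester nor C2 is attacked and the para-quinone-methide opening of the C3–O4 bond, which would scramble C3, is not triggered.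

**Compound list**

1 | 3,4-dihydroxybenzaldehyde | O=Cc1ccc(O)c(O)c1 | starting material
2 | 3-hydroxy-4-(4-methoxybenzyloxy)benzaldehyde | COc1ccc(COc2ccc(C=O)cc2O)cc1 | intermediate
3 | 3,4-dihydroxybenzoic acid | O=C(O)c1ccc(O)c(O)c1 | starting material
4 | tert-butyldimethylsilyl 3,4-bis(tert-butyldimethylsilyloxy)benzoate | CC(C)(C)[Si](C)(C)OC(=O)c1ccc(O[Si](C)(C)C(C)(C)C)c(O[Si](C)(C)C(C)(C)C)c1 | intermediate (not isolated)
5 | 3,4-bis(tert-butyldimethylsilyloxy)benzoic acid | O=C(O)c1ccc(O[Si](C)(C)C(C)(C)C)c(O[Si](C)(C)C(C)(C)C)c1 | intermediate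
6 | Meldrum's acid (2,2-dimethyl-1,3-dioxane-4,6-dione) | CC1(C)OC(=O)CC(=O)O1 | starting material
7 | 5-{[3,4-bis(tert-butyldimethylsilyloxy)phenyl](hydroxy)methylidene}-2,2-dimethyl-1,3-dioxane-4,6-dione | CC1(C)OC(=O)C(=C(O)c2ccc(O[Si](C)(C)C(C)(C)C)c(O[Si](C)(C)C(C)(C)C)c2)C(=O)O1 | intermediate (not isolated)
8 | tert-butyl 3-[3,4-bis(tert-butyldimethylsilyloxy)phenyl]-3-oxopropanoate | CC(C)(C)OC(=O)CC(=O)c1ccc(O[Si](C)(C)C(C)(C)C)c(O[Si](C)(C)C(C)(C)C)c1 | intermediate
9 | tert-butyl 3-[3,4-bis(tert-butyldimethylsilyloxy)phenyl]-2-diazo-3-oxopropanoate | CC(C)(C)OC(=O)C(=[N+]=[N-])C(=O)c1ccc(O[Si](C)(C)C(C)(C)C)c(O[Si](C)(C)C(C)(C)C)c1 | intermediate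
10 | racemic tert-butyl 3-[3,4-bis(tert-butyldimethylsilyloxy)phenyl]-2-[5-formyl-2-(4-methoxybenzyloxy)phenoxy]-3-oxopropanoate | CC(C)(C)OC(=O)C(Oc1cc(C=O)ccc1OCc1ccc(OC)cc1)C(=O)c1ccc(O[Si](C)(C)C(C)(C)C)c(O[Si](C)(C)C(C)(C)C)c1 | intermediate
11 | tert-butyl 3-[3,4-bis(tert-butyldimethylsilyloxy)phenyl]-2-(5-formyl-2-hydroxyphenoxy)-3-oxopropanoate | CC(C)(C)OC(=O)C(Oc1cc(C=O)ccc1O)C(=O)c1ccc(O[Si](C)(C)C(C)(C)C)c(O[Si](C)(C)C(C)(C)C)c1 | intermediate (not isolated)
12 | tert-butyl 3-[3,4-bis(tert-butyldimethylsilyloxy)phenyl]-7-formyl-3-hydroxy-2,3-dihydro-1,4-benzodioxine-2-carboxylate (mixture of stereoisomers) | CC(C)(C)OC(=O)C1Oc2cc(C=O)ccc2OC1(O)c1ccc(O[Si](C)(C)C(C)(C)C)c(O[Si](C)(C)C(C)(C)C)c1 | intermediate (not isolated)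
13 | tert-butyl 3-[3,4-bis(tert-butyldimethylsilyloxy)phenyl]-7-formyl-1,4-benzodioxine-2-carboxylate | CC(C)(C)OC(=O)C1=C(c2ccc(O[Si](C)(C)C(C)(C)C)c(O[Si](C)(C)C(C)(C)C)c2)Oc2ccc(C=O)cc2O1 | intermediate
14 | 3-[3,4-bis(tert-butyldimethylsilyloxy)phenyl]-7-formyl-1,4-benzodioxine-2-carboxylic acid | O=Cc1ccc2c(c1)OC(C(=O)O)=C(c1ccc(O[Si](C)(C)C(C)(C)C)c(O[Si](C)(C)C(C)(C)C)c1)O2 | intermediate
15 | (2S,3S)-3-[3,4-bis(tert-butyldimethylsilyloxy)phenyl]-7-formyl-2,3-dihydro-1,4-benzodioxine-2-carboxylic acid | O=Cc1ccc2c(c1)O[C@H](C(=O)O)[C@H](c1ccc(O[Si](C)(C)C(C)(C)C)c(O[Si](C)(C)C(C)(C)C)c1)O2 | intermediate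
16 | vanillin | COc1cc(C=O)ccc1O | starting material
17 | N-acetylglycine | CC(=O)NCC(=O)O | starting material
18 | 4-acetoxy-3-methoxybenzaldehyde (vanillin acetate) | COc1cc(C=O)ccc1OC(C)=O | intermediate (not isolated)
19 | 2-methyloxazol-5(4H)-one | CC1=NCC(=O)O1 | intermediate (not isolated)
20 | (Z)-4-(4-acetoxy-3-methoxybenzylidene)-2-methyloxazol-5(4H)-one | CC1=N/C(=C\c2ccc(OC(C)=O)c(OC)c2)C(=O)O1 | intermediate
21 | (Z)-2-acetamido-3-(4-hydroxy-3-methoxyphenyl)prop-2-enoic acid | COc1cc(/C=C(\NC(C)=O)C(=O)O)ccc1O | intermediate (not isolated)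
22 | 3-(4-hydroxy-3-methoxyphenyl)-2-oxopropanoic acid (drawn as the keto form) | COc1cc(CC(=O)C(=O)O)ccc1O | intermediate
23 | (R)-2-hydroxy-3-(4-hydroxy-3-methoxyphenyl)propanoic acid | COc1cc(C[C@@H](O)C(=O)O)ccc1O | intermediate
24 | benzyl (R)-3-(4-benzyloxy-3-methoxyphenyl)-2-hydroxypropanoate | COc1cc(C[C@@H](O)C(=O)OCc2ccccc2)ccc1OCc1ccccc1 | intermediate
25 | 3-{[(R)-1-benzyloxy-3-(4-benzyloxy-3-methoxyphenyl)-1-oxopropan-2-yl]oxy}-3-oxopropanoic acid | COc1cc(C[C@@H](OC(=O)CC(=O)O)C(=O)OCc2ccccc2)ccc1OCc1ccccc1 | intermediate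
26 | (R)-2-(carboxyacetoxy)-3-(4-hydroxy-3-methoxyphenyl)propanoic acid | COc1cc(C[C@@H](OC(=O)CC(=O)O)C(=O)O)ccc1O | intermediate
27 | arylidenemalonic half ester from 15 and 26 (alkene geometry not defined) | COc1cc(C[C@@H](OC(=O)C(=Cc2ccc3c(c2)O[C@H](C(=O)O)[C@H](c2ccc(O[Si](C)(C)C(C)(C)C)c(O[Si](C)(C)C(C)(C)C)c2)O3)C(=O)O)C(=O)O)ccc1O | intermediate (not isolated)
28 | bis(tert-butyldimethylsilyl) ether of the target | COc1cc(C[C@@H](OC(=O)/C=C/c2ccc3c(c2)O[C@H](C(=O)O)[C@H](c2ccc(O[Si](C)(C)C(C)(C)C)c(O[Si](C)(C)C(C)(C)C)c2)O3)C(=O)O)ccc1O | intermediate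
29 | CNP0249420.1 | COc1cc(C[C@@H](OC(=O)/C=C/c2ccc3c(c2)O[C@H](C(=O)O)[C@H](c2ccc(O)c(O)c2)O3)C(=O)O)ccc1O | target

**Step count**

- Total step count: 16.
- Longest linear sequence: 9 steps (3 → 5 → 8 → 9 → 10 → 13 → 14 → 15 → 28 → 29). The vanillin branch needs 8 steps to the target.

**Steps most likely to fail**

**Step 8 (the labelled step).** Turnover may stall at the crowded, doubly oxygenated alkene, the facial selectivity may be poor, or the formyl group may be reduced in competition.

The fallback gives up catalyst control and uses known chemistry only. It sets out from ester 13.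
- The aldehyde of 13 is masked with HC(OMe)3 and pyridinium tosylate in MeOH as tert-butyl 3-[3,4-bis(tert-butyldimethylsilyloxy)phenyl]-7-(dimethoxymethyl)-1,4-benzodioxine-2-carboxylate F1.
- Heterogeneous syn hydrogenation (H2, 50 bar, 10% Pd/C, EtOAc with a trace of Et3N) is the established way from 1,4-benzodioxines to cis-2,3-disubstituted benzodioxanes. It should give racemic cis tert-butyl 3-[3,4-bis(tert-butyldimethylsilyloxy)phenyl]-7-(dimethoxymethyl)-2,3-dihydro-1,4-benzodioxine-2-carboxylate F2.
- Preparative chromatography on a polysaccharide chiral stationary phase would deliver tert-butyl (2S,3S)-3-[3,4-bis(tert-butyldimethylsilyloxy)phenyl]-7-(dimethoxymethyl)-2,3-dihydro-1,4-benzodioxine-2-carboxylate F3.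
- 85% aq H3PO4 in toluene at rt removes the acetal and the tert-butyl group under acid too weak to ionise the benzylic C3–O4 bond. This brings the material back to the route at 15.

**Step 6.** The tert-butyl group may be lost before the ring has closed and shed water. The β-keto acid would then decarboxylate. Incomplete dehydration of the hemiketal under the deliberately weak acid is the other failure mode.

The fallback changes the design of the precursor to an ester that cannot ionise. It sets out from 5 and 6.
- The crude acyl Meldrum's acid 7 is heated with 2,2,2-trichloroethanol instead of tert-butanol to give 2,2,2-trichloroethyl 3-[3,4-bis(tert-butyldimethylsilyloxy)phenyl]-3-oxopropanoate F4.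
- Diazo transfer as in step 4 gives 2,2,2-trichloroethyl 3-[3,4-bis(tert-butyldimethylsilyloxy)phenyl]-2-diazo-3-oxopropanoate F5.
- O–H insertion into 2 as in step 5 gives 2,2,2-trichloroethyl 3-[3,4-bis(tert-butyldimethylsilyloxy)phenyl]-2-[5-formyl-2-(4-methoxybenzyloxy)phenoxy]-3-oxopropanoate F6.
- Ether cleavage and dehydration can now be forced (TFA/CH2Cl2 1:1 with anisole, then TsOH in toluene with azeotropic removal of water). The product is 2,2,2-trichloroethyl 3-[3,4-bis(tert-butyldimethylsilyloxy)phenyl]-7-formyl-1,4-benzodioxine-2-carboxylate F7.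
- Reductive cleavage with Zn dust in THF/aq NH4OAc rejoins the route at 14.

**Step 15.** The half ester may decarboxylate before it has condensed, the donor-substituted aldehyde may react sluggishly, and the warm amine medium may strip the silyl groups. Loss of the silyl groups would open the quinone-methide path to the trans isomer.

The fallback replaces the decarboxylative condensation by a phosphonate olefination at room temperature. It sets out from alcohol 24.
- Alcohol 24 is acylated with diethylphosphonoacetic acid (DCC, DMAP, CH2Cl2) to benzyl (R)-3-(4-benzyloxy-3-methoxyphenyl)-2-[2-(diethoxyphosphoryl)acetoxy]propanoate F8.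
- Hydrogenolysis (H2, 10% Pd/C, THF) gives (R)-2-[2-(diethoxyphosphoryl)acetoxy]-3-(4-hydroxy-3-methoxyphenyl)propanoic acid F9.
- An E-selective Horner–Wadsworth–Emmons reaction with aldehyde 15 under Masamune–Roush conditions (LiCl, excess i-Pr2NEt, MeCN, rt) keeps both acids as carboxylates. It comes back to the route at 28.

**Further compounds**

F1 | step 8 | tert-butyl 3-[3,4-bis(tert-butyldimethylsilyloxy)phenyl]-7-(dimethoxymethyl)-1,4-benzodioxine-2-carboxylate | COC(OC)c1ccc2c(c1)OC(C(=O)OC(C)(C)C)=C(c1ccc(O[Si](C)(C)C(C)(C)C)c(O[Si](C)(C)C(C)(C)C)c1)O2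
F2 | step 8 | racemic cis tert-butyl 3-[3,4-bis(tert-butyldimethylsilyloxy)phenyl]-7-(dimethoxymethyl)-2,3-dihydro-1,4-benzodioxine-2-carboxylate (both enantiomers) | COC(OC)c1ccc2c(c1)O[C@H](C(=O)OC(C)(C)C)[C@H](c1ccc(O[Si](C)(C)C(C)(C)C)c(O[Si](C)(C)C(C)(C)C)c1)O2.COC(OC)c1ccc2c(c1)O[C@@H](C(=O)OC(C)(C)C)[C@@H](c1ccc(O[Si](C)(C)C(C)(C)C)c(O[Si](C)(C)C(C)(C)C)c1)O2
F3 | step 8 | tert-butyl (2S,3S)-3-[3,4-bis(tert-butyldimethylsilyloxy)phenyl]-7-(dimethoxymethyl)-2,3-dihydro-1,4-benzodioxine-2-carboxylate | COC(OC)c1ccc2c(c1)O[C@H](C(=O)OC(C)(C)C)[C@H](c1ccc(O[Si](C)(C)C(C)(C)C)c(O[Si](C)(C)C(C)(C)C)c1)O2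
F4 | step 6 | 2,2,2-trichloroethyl 3-[3,4-bis(tert-butyldimethylsilyloxy)phenyl]-3-oxopropanoate | O=C(CC(=O)c1ccc(O[Si](C)(C)C(C)(C)C)c(O[Si](C)(C)C(C)(C)C)c1)OCC(Cl)(Cl)Cl
F5 | step 6 | 2,2,2-trichloroethyl 3-[3,4-bis(tert-butyldimethylsilyloxy)phenyl]-2-diazo-3-oxopropanoate | O=C(OCC(Cl)(Cl)Cl)C(=[N+]=[N-])C(=O)c1ccc(O[Si](C)(C)C(C)(C)C)c(O[Si](C)(C)C(C)(C)C)c1
F6 | step 6 | 2,2,2-trichloroethyl 3-[3,4-bis(tert-butyldimethylsilyloxy)phenyl]-2-[5-formyl-2-(4-methoxybenzyloxy)phenoxy]-3-oxopropanoate (racemic) | O=C(OCC(Cl)(Cl)Cl)C(Oc1cc(C=O)ccc1OCc1ccc(OC)cc1)C(=O)c1ccc(O[Si](C)(C)C(C)(C)C)c(O[Si](C)(C)C(C)(C)C)c1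
F7 | step 6 | 2,2,2-trichloroethyl 3-[3,4-bis(tert-butyldimethylsilyloxy)phenyl]-7-formyl-1,4-benzodioxine-2-carboxylate | O=Cc1ccc2c(c1)OC(C(=O)OCC(Cl)(Cl)Cl)=C(c1ccc(O[Si](C)(C)C(C)(C)C)c(O[Si](C)(C)C(C)(C)C)c1)O2
F8 | step 15 | benzyl (R)-3-(4-benzyloxy-3-methoxyphenyl)-2-[2-(diethoxyphosphoryl)acetoxy]propanoate | COc1cc(C[C@@H](OC(=O)CP(=O)(OCC)OCC)C(=O)OCc2ccccc2)ccc1OCc1ccccc1
F9 | step 15 | (R)-2-[2-(diethoxyphosphoryl)acetoxy]-3-(4-hydroxy-3-methoxyphenyl)propanoic acid | COc1cc(C[C@@H](OC(=O)CP(=O)(OCC)OCC)C(=O)O)ccc1O
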